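**Retrosynthetic overview**
1. The enone carbonyl comes from chemoselective oxidation of a cyclohex-5-ene-1,2,4-triol. The carbinol that becomes C1=O serves only as a stereochemical relay and is then destroyed.
2. The only ring, the carbocycle, is closed late at C2=C3 by ring-closing metathesis of an acyclic octadiene-triol.
3. The key disconnection is C4–C5. The carbonyl carbon of acrolein is made nucleophilic as a γ-acetoxyallylindium (an α-hydroxyallyl anion equivalent) and joined to a ketone carbonyl carbon. This one bond sets both diol stereocentres.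
4. The β-hydroxy ketone comes from a catalytic enantioselective Mukaiyama aldol of a methyl ketone silyl enol ether with a second acrolein, used in its normal polarity.
5. The methyl ketone comes from oleic acid and MeLi. The carboxyl carbon becomes ring carbon C5, and the Z-olefin and the 17-carbon chain are bought.

Assumption: commercial oleic acid of at least 99 % Z purity is used. Ring atoms are numbered as in the target (C1 carbonyl, C2=C3, C4 secondary carbinol, C5 tertiary carbinol, C6 methylene), and the SMILES corresponds to the (4R,5S) cis-diol.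

**Step 1**
Reactants: 1 oleic acid; 2 methyllithium
Product: 4 (10Z)-nonadec-10-en-2-one, via dilithium gem-diolate 3 (not isolated)
Conditions: MeLi (2.2 equiv), Et2O, 0 °C to rt; then H2O, 0 °C
Reagents that add atoms: methyllithium, [Li]C
Why: Addition of the organolithium to the lithium carboxylate stops at the gem-diolate 3, which collapses to the methyl ketone only on aqueous work-up, and the isolated Z-olefin is inert (ketone synthesis from a carboxylic acid and an organolithium).

**Step 2**
Reactants: 4 (10Z)-nonadec-10-en-2-one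
Product: 5 trimethyl[(10Z)-nonadeca-1,10-dien-2-yloxy]silane
Conditions: LiN(iPr)2 (1.1 equiv), Me3SiCl (1.3 equiv, present from the start), THF, −78 °C
Reagents that add atoms: chlorotrimethylsilane, C[Si](C)(C)Cl
Why: The hindered amide base removes a methyl proton faster than a C3 proton and the enolate is trapped at once, so the terminal silyl enol ether forms regioselectively (kinetic enolate silylation).

**Step 3**
Reactants: 5 trimethyl[(10Z)-nonadeca-1,10-dien-2-yloxy]silane; 6 acrolein
Product: 8 (3S,13Z)-3-hydroxydocosa-1,13-dien-5-one, via trichlorosilyl aldolate 7 (not isolated)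
Conditions: SiCl4 (1.5 equiv), binaphthyldiamine-derived chiral bisphosphoramide (5 mol %, the enantiomer that directs Si-face attack), iPr2NEt (10 mol %), CH2Cl2, −78 °C; then sat. aq NaHCO3
Reagents that add atoms: acrolein, C=CC=O
Why: The phosphoramide-activated SiCl4 binds acrolein in a chiral cationic silicon complex and the silyl enol ether attacks the Si face in 1,2-fashion through an open transition state, which sets the S carbinol centre (Lewis-base-catalysed enantioselective Mukaiyama aldol addition).

**Step 4**
Reactants: 6 acrolein; 9 acetyl bromide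
Product: 10 3-bromoprop-1-en-1-yl acetate (E/Z mixture)
Conditions: ZnCl2 (2 mol %), CH2Cl2, −20 °C to rt
Reagents that add atoms: acetyl bromide, CC(=O)Br
Why: The acyl bromide adds across the enal with O-acylation and bromide delivery to the β-carbon, which turns the former carbonyl carbon into an enol-ester terminus ready for polarity reversal (1,4-addition of an acyl halide to an enal).

**Step 5**
Reactants: 8 (3S,13Z)-3-hydroxydocosa-1,13-dien-5-one; 10 3-bromoprop-1-en-1-yl acetate
Product: 13 (3R,4S,6S)-4-[(8Z)-heptadec-8-en-1-yl]octa-1,7-diene-3,4,6-triol, via (Z)-3-acetoxyallylindium dibromide 11 (not isolated), via C3 monoacetate 12 (not isolated)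
Conditions: In powder (1.5 equiv), 10 (2 equiv), THF, 25 °C; aq NH4Cl work-up, crude 12 into K2CO3 (0.2 equiv), MeOH, 0 °C
Reagents that add atoms: 3-bromoprop-1-en-1-yl acetate, CC(=O)OC=CCBr
Why: Proposed new method: indium inserts into the C–Br bond to give the internally chelated Z-allylindium 11, an α-hydroxyallyl anion equivalent in which the former acrolein carbonyl carbon is nucleophilic; this carbon attacks the ketone carbonyl carbon of 8 in a chair transition state whose trivalent indium is also held by the free hydroxyl (bicyclic chelate with the hydroxyalkyl arm axial, the long chain equatorial and the vinyl group exo), so the S carbinol relays to 4S, the axial acetoxy group of the Z-reagent gives 3R (the erythro pair that becomes the cis-diol), and mild methanolysis then removes the acetate; the closest known reaction types are the indium Barbier acetoxyallylation of aldehydes and the chelation-controlled allylindation of β-hydroxy carbonyl compounds.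

**Step 6**
Reactants: 13 (3R,4S,6S)-4-[(8Z)-heptadec-8-en-1-yl]octa-1,7-diene-3,4,6-triol
Product: 14 (1R,2S,4S)-2-[(8Z)-heptadec-8-en-1-yl]cyclohex-5-ene-1,2,4-triol
Conditions: second-generation Grubbs catalyst RuCl2(=CHPh)(PCy3)(H2IMes) (3 mol %), 1,4-benzoquinone (10 mol %), CH2Cl2 (5 mM), 40 °C, argon sparge, 1–2 h
Reagents that add atoms: none
Why: Ring-closing metathesis of the two monosubstituted allylic-carbinol olefins to a six-membered ring is much faster at high dilution than intermolecular metathesis of the remote internal Z-olefin, benzoquinone suppresses ruthenium hydride isomerisation, and no stereocentre is touched.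

**Step 7**
Reactants: 14 (1R,2S,4S)-2-[(8Z)-heptadec-8-en-1-yl]cyclohex-5-ene-1,2,4-triol
Product: 17 (4R,5S)-4,5-dihydroxy-5-[(8Z)-heptadec-8-en-1-yl]cyclohex-2-en-1-one, via triol phenylboronate 15 (not isolated), via enone phenylboronate 16 (not isolated)
Conditions: PhB(OH)2 (1.05 equiv), 4 Å MS, CH2Cl2, rt; then Dess–Martin periodinane (1.2 equiv), 0 °C to rt; then pinacol (3 equiv), rt; neutral silica
Reagents that add atoms: none
Why: The cis-1,2-diol is tied up as its five-membered phenylboronate (the trans-disposed C4 hydroxyl of 14 cannot join), so the periodinane oxidises only the remaining secondary allylic alcohol, and exchange of boron to pinacol frees the diol without the acid or base that would dehydrate the product to the hydroquinone (transient boronate protection and Dess–Martin oxidation).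

**Compound list**
1 | oleic acid | CCCCCCCC/C=C\CCCCCCCC(=O)O | starting material
2 | methyllithium | [Li]C | starting material
3 | dilithium (10Z)-nonadec-10-ene-2,2-diolate | CCCCCCCC/C=C\CCCCCCCC(C)([O-])[O-].[Li+].[Li+] | intermediate (not isolated)
4 | (10Z)-nonadec-10-en-2-one | CCCCCCCC/C=C\CCCCCCCC(C)=O | intermediate
5 | trimethyl[(10Z)-nonadeca-1,10-dien-2-yloxy]silane | CCCCCCCC/C=C\CCCCCCCC(=C)O[Si](C)(C)C | intermediate
6 | acrolein | C=CC=O | starting material
7 | (3S,13Z)-3-(trichlorosilyloxy)docosa-1,13-dien-5-one | CCCCCCCC/C=C\CCCCCCCC(=O)C[C@H](O[Si](Cl)(Cl)Cl)C=C | intermediate (not isolated)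
8 | (3S,13Z)-3-hydroxydocosa-1,13-dien-5-one | CCCCCCCC/C=C\CCCCCCCC(=O)C[C@H](O)C=C | intermediate
9 | acetyl bromide | CC(=O)Br | starting material
10 | 3-bromoprop-1-en-1-yl acetate (E/Z mixture) | CC(=O)OC=CCBr | intermediate
11 | (Z)-3-acetoxyallylindium dibromide | CC(=O)O/C=C\C[In](Br)Br | intermediate (not isolated)
12 | (3R,4S,6S)-4,6-dihydroxy-4-[(8Z)-heptadec-8-en-1-yl]octa-1,7-dien-3-yl acetate | CCCCCCCC/C=C\CCCCCCC[C@](O)(C[C@H](O)C=C)[C@H](OC(C)=O)C=C | intermediate (not isolated)
13 | (3R,4S,6S)-4-[(8Z)-heptadec-8-en-1-yl]octa-1,7-diene-3,4,6-triol | CCCCCCCC/C=C\CCCCCCC[C@](O)(C[C@H](O)C=C)[C@H](O)C=C | intermediate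
14 | (1R,2S,4S)-2-[(8Z)-heptadec-8-en-1-yl]cyclohex-5-ene-1,2,4-triol | CCCCCCCC/C=C\CCCCCCC[C@]1(O)C[C@H](O)C=C[C@H]1O | intermediate
15 | cyclic phenylboronate of the C1/C2 cis-diol of 14, C4 hydroxyl free | CCCCCCCC/C=C\CCCCCCC[C@]12C[C@H](O)C=C[C@H]1OB(c1ccccc1)O2 | intermediate (not isolated)
16 | cyclic phenylboronate of the C4/C5 cis-diol of 17 | CCCCCCCC/C=C\CCCCCCC[C@]12CC(=O)C=C[C@H]1OB(c1ccccc1)O2 | intermediate (not isolated)
17 | (4R,5S)-4,5-dihydroxy-5-[(8Z)-heptadec-8-en-1-yl]cyclohex-2-en-1-one | CCCCCCCC/C=C\CCCCCCC[C@]1(O)CC(=O)C=C[C@H]1O | target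

**Step count**
Total steps: 7. Longest linear sequence: 6 (steps 1, 2, 3, 5, 6, 7).

**The three steps most likely to fail**

Step 5. An unactivated dialkyl ketone may react slowly with the stabilised allylindium, and both new stereocentres rest on the chelate model.
- The fallback sets out from 8 and comes back at 14. It uses an acryloyl anion equivalent and sets C4 later, inside the ring.
- 8 is treated with 1-lithio-1-methoxyallene (3 equiv, from methoxyallene and n-BuLi, THF, −78 °C). The lithium alkoxide of the hydroxyl chelates the ketone. The product is (3S,5S,13Z)-5-(1-methoxypropa-1,2-dien-1-yl)docosa-1,13-diene-3,5-diol F1.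
- Dilute aqueous H2SO4 in THF hydrolyses the allenyl ether to (4S,6S)-4,6-dihydroxy-4-[(8Z)-heptadec-8-en-1-yl]octa-1,7-dien-3-one F2.
- Ring-closing metathesis with second-generation Hoveyda–Grubbs catalyst RuCl2(=CH-C6H4-2-OiPr)(H2IMes) gives (4S,6S)-4,6-dihydroxy-6-[(8Z)-heptadec-8-en-1-yl]cyclohex-2-en-1-one F3.
- Luche reduction (NaBH4, CeCl3·7H2O, MeOH, −78 °C) delivers hydride axially, anti to the axial tertiary hydroxyl, and gives 14.

Step 7. The boronate may form incompletely or exchange slowly, and two allylic carbinols then compete for the oxidant.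
- The fallback sets out from 12 and comes back at 17. 12 is purified instead of being methanolysed, so the acetate from the key step differentiates the two carbinols.
- Ring-closing metathesis under the step 6 conditions gives (1R,4S,6S)-4,6-dihydroxy-6-[(8Z)-heptadec-8-en-1-yl]cyclohex-2-en-1-yl acetate F4.
- MnO2 in CH2Cl2 oxidises its only free secondary alcohol to (1R,6S)-6-hydroxy-6-[(8Z)-heptadec-8-en-1-yl]-4-oxocyclohex-2-en-1-yl acetate F5.
- Candida antarctica lipase B with MeOH in MTBE at 30 °C removes the acetate at neutral pH and gives 17.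

Step 3. Acrolein is a small, polymerisable aldehyde and the enantiomeric excess may fall short.
- The fallback sets out from 4 and comes back at 8. It makes the aldol racemic and resolves it.
- The lithium enolate of 4 (LiN(iPr)2, THF, −78 °C) is added to acrolein to give racemic (13Z)-3-hydroxydocosa-1,13-dien-5-one F6.
- Sharpless kinetic resolution (Ti(OiPr)4, D-(−)-diisopropyl tartrate, t-BuOOH 0.6 equiv, 4 Å MS, CH2Cl2, −20 °C) epoxidises the R enantiomer faster.
- Unreacted 8 is recovered in high enantiomeric purity, in at most half of the mass.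

**Further compounds**
F1 | step 5 | (3S,5S,13Z)-5-(1-methoxypropa-1,2-dien-1-yl)docosa-1,13-diene-3,5-diol | CCCCCCCC/C=C\CCCCCCC[C@](O)(C[C@H](O)C=C)C(OC)=C=C
F2 | step 5 | (4S,6S)-4,6-dihydroxy-4-[(8Z)-heptadec-8-en-1-yl]octa-1,7-dien-3-one | CCCCCCCC/C=C\CCCCCCC[C@](O)(C[C@H](O)C=C)C(=O)C=C
F3 | step 5 | (4S,6S)-4,6-dihydroxy-6-[(8Z)-heptadec-8-en-1-yl]cyclohex-2-en-1-one | CCCCCCCC/C=C\CCCCCCC[C@]1(O)C[C@H](O)C=CC1=O
F4 | step 7 | (1R,4S,6S)-4,6-dihydroxy-6-[(8Z)-heptadec-8-en-1-yl]cyclohex-2-en-1-yl acetate | CCCCCCCC/C=C\CCCCCCC[C@]1(O)C[C@H](O)C=C[C@H]1OC(C)=O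
F5 | step 7 | (1R,6S)-6-hydroxy-6-[(8Z)-heptadec-8-en-1-yl]-4-oxocyclohex-2-en-1-yl acetate | CCCCCCCC/C=C\CCCCCCC[C@]1(O)CC(=O)C=C[C@H]1OC(C)=O
F6 | step 3 | racemic (13Z)-3-hydroxydocosa-1,13-dien-5-one | CCCCCCCC/C=C\CCCCCCCC(=O)CC(O)C=C
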